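**Retrosynthetic overview**

1. Flavan numbering is used for both units; the upper unit has rings A (benzo), B (catechol) and C (pyran), the lower unit rings D, E and F likewise. The last disconnection is hydrogenolysis of eight benzyl ethers from an octa-O-benzyl dimer whose upper 7-OH is free.
2. Key disconnection: the aryl ether bond O1–C8a of ring C. Ring A is carried as a plain 4-substituted phenol with no oxygen or halogen at C8a. In one telescoped operation it is dearomatised to a p-quinol, closed by 6-exo oxa-Michael addition of the C2 hydroxyl, and rearomatised by loss of water.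
3. Enabling feature: in ring A the 7-OH is para to C4a, and O1 sits on C8a, meta to the 7-OH. C8a is therefore a β-carbon of the 4-alkyl-4-hydroxycyclohexa-2,5-dienone that corresponds to ring A. Its two β-carbons (C8a and C5) give the same chroman once the ring is aromatic again.
4. The acyclic precursor comes from a chalcone epoxide (4-hydroxybenzaldehyde plus 3,4-bis(benzyloxy)acetophenone) and the protected lower flavan. Friedel–Crafts opening at C4 with inversion forms the C4–C6 interflavan bond and the 3,4-cis relation in the open chain; C3–O benzylation and chelation-controlled reduction then give the anti C2/C3 pair (2,3-trans after closure).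
5. The lower flavan (tetra-O-benzylmesquitol) comes from gallacetophenone via a second chalcone epoxide and a dihydroflavonol. Ring order: ring F (step 5), then ring C (step 13); rings B, D and E arrive aromatic, ring A is dearomatised and rearomatised in the key step.

Key step: step 13

Assumption: poly-L-leucine is taken to give the (αR,βS)-epoxide of chalcone 5 and the cinchonidinium catalyst of step 9 the (αS,βR)-epoxide of chalcone 14, as these catalyst families do with simple chalcones; if a sense were reversed, poly-D-leucine or the cinchonine-derived salt would be used.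
Remark: the CIP descriptor of the upper C4 is R in 22 and 23 and S in 24 with unchanged geometry, because debenzylation of the lower 7-oxygen changes the priority order at C4.

**Route**

Step 1
Reactants: 1 2',3',4'-trihydroxyacetophenone
Product: 2 1-[3,4-bis(benzyloxy)-2-hydroxyphenyl]ethan-1-one
Conditions: BnBr (2.1 equiv), K2CO3, acetone, reflux
Reagents that add atoms: benzyl bromide, BrCc1ccccc1
Why: Williamson etherification; the 2-hydroxyl is hydrogen-bonded to the acetyl carbonyl and least reactive, so two equivalents of benzyl bromide should alkylate O3 and O4 only.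

Step 2
Reactants: 2 1-[3,4-bis(benzyloxy)-2-hydroxyphenyl]ethan-1-one
Product: 3 1-[3,4-bis(benzyloxy)-2-(methoxymethoxy)phenyl]ethan-1-one
Conditions: NaH, MOMCl, DMF, 0 °C to rt
Reagents that add atoms: chloromethyl methyl ether, COCCl
Why: Williamson-type O-alkylation of the sodium phenolate masks the last phenol as an acid-labile acetal that should survive the basic steps 3 and 4.

Step 3
Reactants: 3 1-[3,4-bis(benzyloxy)-2-(methoxymethoxy)phenyl]ethan-1-one; 4 3,4-bis(benzyloxy)benzaldehyde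
Product: 5 (E)-1-[3,4-bis(benzyloxy)-2-(methoxymethoxy)phenyl]-3-[3,4-bis(benzyloxy)phenyl]prop-2-en-1-one
Conditions: KOH (aq.), EtOH/THF, rt
Reagents that add atoms: none
Why: Claisen–Schmidt condensation; E1cB dehydration of the aldol should give the conjugated E-enone.

Step 4
Reactants: 5 (E)-1-[3,4-bis(benzyloxy)-2-(methoxymethoxy)phenyl]-3-[3,4-bis(benzyloxy)phenyl]prop-2-en-1-one
Product: 6 [3,4-bis(benzyloxy)-2-(methoxymethoxy)phenyl][(2R,3S)-3-[3,4-bis(benzyloxy)phenyl]oxiran-2-yl]methanone (trans; αR,βS)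
Conditions: poly-L-leucine, urea–H2O2, 1,8-diazabicyclo[5.4.0]undec-7-ene (DBU), THF, rt
Reagents that add atoms: urea–hydrogen peroxide, NC(N)=O.OO
Why: Juliá–Colonna epoxidation (Weitz–Scheffer addition of hydroperoxide inside the helical peptide), which should deliver oxygen to one enone face and give the trans (αR,βS)-epoxide.

Step 5
Reactants: 6 [3,4-bis(benzyloxy)-2-(methoxymethoxy)phenyl][(2R,3S)-3-[3,4-bis(benzyloxy)phenyl]oxiran-2-yl]methanone
Product: 8 (2R,3R)-7,8-bis(benzyloxy)-2-[3,4-bis(benzyloxy)phenyl]-3-hydroxychroman-4-one, via 2'-hydroxy epoxy ketone 7 (not isolated)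
Conditions: conc. HCl, MeOH/THF, 50 °C
Reagents that add atoms: none
Why: acid removes the methoxymethyl acetal and the freed phenol opens the protonated epoxide at the benzylic Cβ (6-endo-tet, SN2-type, inversion), so the trans epoxide should give the 2,3-trans dihydroflavonol with Cα (C3) untouched.

Step 6
Reactants: 8 (2R,3R)-7,8-bis(benzyloxy)-2-[3,4-bis(benzyloxy)phenyl]-3-hydroxychroman-4-one
Product: 10 (2R,3S)-7,8-bis(benzyloxy)-2-[3,4-bis(benzyloxy)phenyl]chroman-3-ol, via flavan-3,4-diol 9 (not isolated)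
Conditions: NaBH4, THF/EtOH, 0 °C; then Et3SiH, CF3CO2H, CH2Cl2, −20 °C
Reagents that add atoms: none
Why: carbonyl reduction followed by ionic hydrogenation; the 4-hydroxyl, para-related to the 7-benzyloxy group through C4a, should ionise readily and the benzylic cation be trapped by the silane, while C2 and C3 are not touched.

Step 7
Reactants: 11 1-[3,4-bis(benzyloxy)phenyl]ethan-1-one; 12 4-hydroxybenzaldehyde
Product: 13 (E)-1-[3,4-bis(benzyloxy)phenyl]-3-(4-hydroxyphenyl)prop-2-en-1-one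
Conditions: KOH (aq. 50%), EtOH, rt to 50 °C; aq. HCl work-up
Reagents that add atoms: none
Why: Claisen–Schmidt condensation, which tolerates the unprotected 4-hydroxybenzaldehyde under excess hydroxide and should give the E-enone.

Step 8
Reactants: 13 (E)-1-[3,4-bis(benzyloxy)phenyl]-3-(4-hydroxyphenyl)prop-2-en-1-one
Product: 14 4-[(E)-3-[3,4-bis(benzyloxy)phenyl]-3-oxoprop-1-en-1-yl]phenyl 2,2-dimethylpropanoate
Conditions: PivCl, Et3N, 4-(dimethylamino)pyridine (cat.), CH2Cl2, 0 °C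
Reagents that add atoms: pivaloyl chloride, CC(C)(C)C(Cl)=O
Why: O-acylation of the phenol; the pivalate is orthogonal to the benzyl ethers and makes ring A a poor cation-stabilising group, which should keep the epoxide opening of step 10 invertive.

Step 9
Reactants: 14 4-[(E)-3-[3,4-bis(benzyloxy)phenyl]-3-oxoprop-1-en-1-yl]phenyl 2,2-dimethylpropanoate
Product: 15 4-[(2R,3S)-3-[3,4-bis(benzyloxy)benzoyl]oxiran-2-yl]phenyl 2,2-dimethylpropanoate (trans; αS,βR)
Conditions: O-benzyl-N-(9-anthracenylmethyl)dihydrocinchonidinium bromide (10 mol%), aq. KOCl, toluene, −40 °C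
Reagents that add atoms: potassium hypochlorite, [K+].[O-]Cl
Why: asymmetric phase-transfer nucleophilic epoxidation (Weitz–Scheffer type); the chiral ammonium hypochlorite ion pair should add to one enone face to give the trans (αS,βR)-epoxide, and the hindered aryl pivalate should survive the cold two-phase base.

Step 10
Reactants: 15 4-[(2R,3S)-3-[3,4-bis(benzyloxy)benzoyl]oxiran-2-yl]phenyl 2,2-dimethylpropanoate; 10 (2R,3S)-7,8-bis(benzyloxy)-2-[3,4-bis(benzyloxy)phenyl]chroman-3-ol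
Product: 16 (2S,3R)-1-[3,4-bis(benzyloxy)phenyl]-2-hydroxy-3-[4-(pivaloyloxy)phenyl]-3-[(2R,3S)-7,8-bis(benzyloxy)-2-[3,4-bis(benzyloxy)phenyl]-3-hydroxychroman-6-yl]propan-1-one
Conditions: BF3·OEt2 (20 mol%), CH2Cl2/(CF3)2CHOH, −20 °C
Reagents that add atoms: none
Why: Friedel–Crafts alkylation by a Lewis-acid-activated aryl epoxide; C6 of 10 (ortho to the 7-benzyloxy group and para to the ring oxygen) should attack the benzylic Cβ anti to the departing oxygen, which sets C4 by inversion and leaves the Cα–O centre (C3) intact.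

Step 11
Reactants: 16 (2S,3R)-1-[3,4-bis(benzyloxy)phenyl]-2-hydroxy-3-[4-(pivaloyloxy)phenyl]-3-[(2R,3S)-7,8-bis(benzyloxy)-2-[3,4-bis(benzyloxy)phenyl]-3-hydroxychroman-6-yl]propan-1-one
Product: 17 (2S,3R)-2-(benzyloxy)-1-[3,4-bis(benzyloxy)phenyl]-3-[4-(pivaloyloxy)phenyl]-3-[(2R,3S)-3,7,8-tris(benzyloxy)-2-[3,4-bis(benzyloxy)phenyl]chroman-6-yl]propan-1-one
Conditions: BnOC(=NH)CCl3 (4 equiv), CF3SO3H (cat.), CH2Cl2/cyclohexane, 0 °C
Reagents that add atoms: benzyl 2,2,2-trichloroacetimidate, N=C(OCc1ccccc1)C(Cl)(Cl)Cl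
Why: acid-catalysed O-benzylation with the trichloroacetimidate, which avoids the base that would enolise the α-hydroxy ketone and caps both secondary hydroxyls so that later only the C2 hydroxyl is free.

Step 12
Reactants: 17 (2S,3R)-2-(benzyloxy)-1-[3,4-bis(benzyloxy)phenyl]-3-[4-(pivaloyloxy)phenyl]-3-[(2R,3S)-3,7,8-tris(benzyloxy)-2-[3,4-bis(benzyloxy)phenyl]chroman-6-yl]propan-1-one
Product: 19 (1R,2S,3R)-2-(benzyloxy)-1-[3,4-bis(benzyloxy)phenyl]-3-(4-hydroxyphenyl)-3-[(2R,3S)-3,7,8-tris(benzyloxy)-2-[3,4-bis(benzyloxy)phenyl]chroman-6-yl]propan-1-ol, via pivalate alcohol 18 (not isolated)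
Conditions: Zn(BH4)2, Et2O/THF, −30 °C; then NaOMe, MeOH, rt
Reagents that add atoms: none
Why: chelation-controlled reduction; zinc should bridge the carbonyl and the α-benzyloxy oxygen so that hydride adds from the face of the small α-hydrogen and gives the anti (1R,2S) diol monoether, after which methoxide cleaves the aryl pivalate by transesterification.

Step 13
Reactants: 19 (1R,2S,3R)-2-(benzyloxy)-1-[3,4-bis(benzyloxy)phenyl]-3-(4-hydroxyphenyl)-3-[(2R,3S)-3,7,8-tris(benzyloxy)-2-[3,4-bis(benzyloxy)phenyl]chroman-6-yl]propan-1-ol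
Product: 23 (2R,3S,4R)-3-(benzyloxy)-2-[3,4-bis(benzyloxy)phenyl]-4-[(2R,3S)-3,7,8-tris(benzyloxy)-2-[3,4-bis(benzyloxy)phenyl]chroman-6-yl]chroman-7-ol, via hydroperoxide 20 (not isolated), via p-quinol 21 (not isolated), via oxa-Michael adduct 22 (not isolated)
Conditions: Oxone (2KHSO5·KHSO4·K2SO4), NaHCO3, MeCN/THF/H2O, rt; Na2S2O3; then DBU (20 mol%), CH2Cl2, rt; then p-toluenesulfonic acid monohydrate (TsOH·H2O), 0 °C to rt
Reagents that add atoms: none
Why: Proposed new method: singlet oxygen released from KHSO5/NaHCO3 should add to the ring A phenolate para to oxygen (at C4a) to give hydroperoxide 20, which thiosulfate reduces to p-quinol 21; under DBU the C2 hydroxyl should add to a dienone β-carbon (the future C8a) to give 22, and TsOH should then enolise the ketone, ionise the angular C4a hydroxyl and expel the C8a proton, so that ring A is aromatic again and the oxygen brought in by Oxone leaves as water. The closest known reaction types are the Oxone-mediated dearomatisation of 4-alkylphenols to p-quinols, the intramolecular oxa-Michael addition of hydroxyalkyl-substituted quinols, and the acid-induced dehydrative rearomatisation of quinol conjugate adducts to meta-substituted phenols; their telescoped use to close a chroman ring is the untested part. Ring C closes through its O1–C8a bond in a 6-exo-trig oxa-Michael mode. No stereocentre of 23 is created: C4a and C8a of 22 are erased on aromatisation, C2 keeps its configuration because its C–O bond is never broken, and C3 and C4 are not involved. Chemoselectivity rests on ring A being the only free phenol (the only ring that singlet oxygen dearomatises) and on the C2 hydroxyl being the only free alcohol (the benzylated C3 oxygen cannot close the competing five-membered ring); site selectivity is not needed because both β-carbons of 21 lead to the same chroman.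

Step 14
Reactants: 23 (2R,3S,4R)-3-(benzyloxy)-2-[3,4-bis(benzyloxy)phenyl]-4-[(2R,3S)-3,7,8-tris(benzyloxy)-2-[3,4-bis(benzyloxy)phenyl]chroman-6-yl]chroman-7-ol
Product: 24 (2R,3S,4S)-2-(3,4-dihydroxyphenyl)-4-[(2R,3S)-2-(3,4-dihydroxyphenyl)-3,7,8-trihydroxychroman-6-yl]chromane-3,7-diol
Conditions: H2 (1 atm), Pd(OH)2/C, THF/MeOH, rt
Reagents that add atoms: none
Why: hydrogenolysis of the eight benzyl ethers under the conditions customary for benzylated proanthocyanidins, which should leave the flavan C2–O1 bonds and all five stereocentres intact.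

**Compound list**

1 | 2',3',4'-trihydroxyacetophenone | CC(=O)c1ccc(O)c(O)c1O | starting material
2 | 1-[3,4-bis(benzyloxy)-2-hydroxyphenyl]ethan-1-one | CC(=O)c1ccc(OCc2ccccc2)c(OCc2ccccc2)c1O | intermediate
3 | 1-[3,4-bis(benzyloxy)-2-(methoxymethoxy)phenyl]ethan-1-one | CC(=O)c1ccc(OCc2ccccc2)c(OCc2ccccc2)c1OCOC | intermediate
4 | 3,4-bis(benzyloxy)benzaldehyde | O=Cc1ccc(OCc2ccccc2)c(OCc2ccccc2)c1 | starting material
5 | (E)-1-[3,4-bis(benzyloxy)-2-(methoxymethoxy)phenyl]-3-[3,4-bis(benzyloxy)phenyl]prop-2-en-1-one | O=C(/C=C/c1ccc(OCc2ccccc2)c(OCc2ccccc2)c1)c1ccc(OCc2ccccc2)c(OCc2ccccc2)c1OCOC | intermediate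
6 | [3,4-bis(benzyloxy)-2-(methoxymethoxy)phenyl][(2R,3S)-3-[3,4-bis(benzyloxy)phenyl]oxiran-2-yl]methanone | O=C(c1ccc(OCc2ccccc2)c(OCc2ccccc2)c1OCOC)[C@@H]1O[C@H]1c1ccc(OCc2ccccc2)c(OCc2ccccc2)c1 | intermediate
7 | [3,4-bis(benzyloxy)-2-hydroxyphenyl][(2R,3S)-3-[3,4-bis(benzyloxy)phenyl]oxiran-2-yl]methanone | O=C(c1ccc(OCc2ccccc2)c(OCc2ccccc2)c1O)[C@@H]1O[C@H]1c1ccc(OCc2ccccc2)c(OCc2ccccc2)c1 | intermediate
8 | (2R,3R)-7,8-bis(benzyloxy)-2-[3,4-bis(benzyloxy)phenyl]-3-hydroxychroman-4-one | c1cc2c(c(OCc3ccccc3)c1OCc1ccccc1)O[C@H](c1ccc(OCc3ccccc3)c(OCc3ccccc3)c1)[C@@H](O)C2=O | intermediate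
9 | (2R,3S,4R)-7,8-bis(benzyloxy)-2-[3,4-bis(benzyloxy)phenyl]chromane-3,4-diol (2,3-trans-3,4-trans; the C4 epimer would react alike) | c1cc2c(c(OCc3ccccc3)c1OCc1ccccc1)O[C@H](c1ccc(OCc3ccccc3)c(OCc3ccccc3)c1)[C@@H](O)[C@@H]2O | intermediate
10 | (2R,3S)-7,8-bis(benzyloxy)-2-[3,4-bis(benzyloxy)phenyl]chroman-3-ol (tetra-O-benzylmesquitol) | c1cc2c(c(OCc3ccccc3)c1OCc1ccccc1)O[C@H](c1ccc(OCc3ccccc3)c(OCc3ccccc3)c1)[C@@H](O)C2 | intermediate
11 | 1-[3,4-bis(benzyloxy)phenyl]ethan-1-one | CC(=O)c1ccc(OCc2ccccc2)c(OCc2ccccc2)c1 | starting material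
12 | 4-hydroxybenzaldehyde | O=Cc1ccc(O)cc1 | starting material
13 | (E)-1-[3,4-bis(benzyloxy)phenyl]-3-(4-hydroxyphenyl)prop-2-en-1-one | O=C(/C=C/c1ccc(O)cc1)c1ccc(OCc2ccccc2)c(OCc2ccccc2)c1 | intermediate
14 | 4-[(E)-3-[3,4-bis(benzyloxy)phenyl]-3-oxoprop-1-en-1-yl]phenyl 2,2-dimethylpropanoate | CC(C)(C)C(=O)Oc1ccc(/C=C/C(=O)c2ccc(OCc3ccccc3)c(OCc3ccccc3)c2)cc1 | intermediate
15 | 4-[(2R,3S)-3-[3,4-bis(benzyloxy)benzoyl]oxiran-2-yl]phenyl 2,2-dimethylpropanoate | O=C(c1ccc(OCc2ccccc2)c(OCc2ccccc2)c1)[C@H]1O[C@@H]1c1ccc(OC(=O)C(C)(C)C)cc1 | intermediate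
16 | (2S,3R)-1-[3,4-bis(benzyloxy)phenyl]-2-hydroxy-3-[4-(pivaloyloxy)phenyl]-3-[(2R,3S)-7,8-bis(benzyloxy)-2-[3,4-bis(benzyloxy)phenyl]-3-hydroxychroman-6-yl]propan-1-one | O=C(c1ccc(OCc2ccccc2)c(OCc2ccccc2)c1)[C@@H](O)[C@H](c1ccc(OC(=O)C(C)(C)C)cc1)c1cc2c(c(OCc3ccccc3)c1OCc1ccccc1)O[C@H](c1ccc(OCc3ccccc3)c(OCc3ccccc3)c1)[C@@H](O)C2 | intermediate
17 | (2S,3R)-2-(benzyloxy)-1-[3,4-bis(benzyloxy)phenyl]-3-[4-(pivaloyloxy)phenyl]-3-[(2R,3S)-3,7,8-tris(benzyloxy)-2-[3,4-bis(benzyloxy)phenyl]chroman-6-yl]propan-1-one | O=C(c1ccc(OCc2ccccc2)c(OCc2ccccc2)c1)[C@@H](OCc1ccccc1)[C@H](c1ccc(OC(=O)C(C)(C)C)cc1)c1cc2c(c(OCc3ccccc3)c1OCc1ccccc1)O[C@H](c1ccc(OCc3ccccc3)c(OCc3ccccc3)c1)[C@@H](OCc1ccccc1)C2 | intermediate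
18 | (1R,2S,3R)-2-(benzyloxy)-1-[3,4-bis(benzyloxy)phenyl]-3-[4-(pivaloyloxy)phenyl]-3-[(2R,3S)-3,7,8-tris(benzyloxy)-2-[3,4-bis(benzyloxy)phenyl]chroman-6-yl]propan-1-ol | O[C@H](c1ccc(OCc2ccccc2)c(OCc2ccccc2)c1)[C@@H](OCc1ccccc1)[C@H](c1ccc(OC(=O)C(C)(C)C)cc1)c1cc2c(c(OCc3ccccc3)c1OCc1ccccc1)O[C@H](c1ccc(OCc3ccccc3)c(OCc3ccccc3)c1)[C@@H](OCc1ccccc1)C2 | intermediate
19 | (1R,2S,3R)-2-(benzyloxy)-1-[3,4-bis(benzyloxy)phenyl]-3-(4-hydroxyphenyl)-3-[(2R,3S)-3,7,8-tris(benzyloxy)-2-[3,4-bis(benzyloxy)phenyl]chroman-6-yl]propan-1-ol | O[C@H](c1ccc(OCc2ccccc2)c(OCc2ccccc2)c1)[C@@H](OCc1ccccc1)[C@H](c1ccc(O)cc1)c1cc2c(c(OCc3ccccc3)c1OCc1ccccc1)O[C@H](c1ccc(OCc3ccccc3)c(OCc3ccccc3)c1)[C@@H](OCc1ccccc1)C2 | intermediate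
20 | 4-hydroperoxy-4-[(1R,2S,3R)-2-(benzyloxy)-3-[3,4-bis(benzyloxy)phenyl]-3-hydroxy-1-[(2R,3S)-3,7,8-tris(benzyloxy)-2-[3,4-bis(benzyloxy)phenyl]chroman-6-yl]propyl]cyclohexa-2,5-dien-1-one | O[C@H](c1ccc(OCc2ccccc2)c(OCc2ccccc2)c1)[C@@H](OCc1ccccc1)[C@H](C1(OO)C=CC(=O)C=C1)c1cc2c(c(OCc3ccccc3)c1OCc1ccccc1)O[C@H](c1ccc(OCc3ccccc3)c(OCc3ccccc3)c1)[C@@H](OCc1ccccc1)C2 | intermediate
21 | 4-hydroxy-4-[(1R,2S,3R)-2-(benzyloxy)-3-[3,4-bis(benzyloxy)phenyl]-3-hydroxy-1-[(2R,3S)-3,7,8-tris(benzyloxy)-2-[3,4-bis(benzyloxy)phenyl]chroman-6-yl]propyl]cyclohexa-2,5-dien-1-one | O[C@H](c1ccc(OCc2ccccc2)c(OCc2ccccc2)c1)[C@@H](OCc1ccccc1)[C@H](C1(O)C=CC(=O)C=C1)c1cc2c(c(OCc3ccccc3)c1OCc1ccccc1)O[C@H](c1ccc(OCc3ccccc3)c(OCc3ccccc3)c1)[C@@H](OCc1ccccc1)C2 | intermediate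
22 | (2R,3S,4R,4aS,8aR)-3-(benzyloxy)-2-[3,4-bis(benzyloxy)phenyl]-4a-hydroxy-4-[(2R,3S)-3,7,8-tris(benzyloxy)-2-[3,4-bis(benzyloxy)phenyl]chroman-6-yl]-2,3,4,4a,8,8a-hexahydro-7H-chromen-7-one (cis-fused; the other cis-fused C4a/C8a isomer would react alike) | O=C1C=C[C@@]2(O)[C@@H](C1)O[C@H](c1ccc(OCc3ccccc3)c(OCc3ccccc3)c1)[C@@H](OCc1ccccc1)[C@H]2c1cc2c(c(OCc3ccccc3)c1OCc1ccccc1)O[C@H](c1ccc(OCc3ccccc3)c(OCc3ccccc3)c1)[C@@H](OCc1ccccc1)C2 | intermediate
23 | (2R,3S,4R)-3-(benzyloxy)-2-[3,4-bis(benzyloxy)phenyl]-4-[(2R,3S)-3,7,8-tris(benzyloxy)-2-[3,4-bis(benzyloxy)phenyl]chroman-6-yl]chroman-7-ol | Oc1ccc2c(c1)O[C@H](c1ccc(OCc3ccccc3)c(OCc3ccccc3)c1)[C@@H](OCc1ccccc1)[C@H]2c1cc2c(c(OCc3ccccc3)c1OCc1ccccc1)O[C@H](c1ccc(OCc3ccccc3)c(OCc3ccccc3)c1)[C@@H](OCc1ccccc1)C2 | intermediate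
24 | (2R,3S,4S)-2-(3,4-dihydroxyphenyl)-4-[(2R,3S)-2-(3,4-dihydroxyphenyl)-3,7,8-trihydroxychroman-6-yl]chromane-3,7-diol (CNP0252692.1) | Oc1ccc2c(c1)O[C@H](c1ccc(O)c(O)c1)[C@@H](O)[C@H]2c1cc2c(c(O)c1O)O[C@H](c1ccc(O)c(O)c1)[C@@H](O)C2 | target

**Step count and risks**

Total step count: 14. Longest linear sequence: 11 steps (steps 1–6, then 10–14); steps 7–9 run in parallel.

Steps most likely to fail:

Step 13 (proposed new method). What may go wrong: acid-induced heterolysis of the C4a–C4 bond of quinol that has not yet cyclised (a benzylic cation stabilised by ring D would leave and hydroquinone would form), dienone–phenol migration, loss of the C4 configuration by reversible deprotonation next to the arenium ion, or oxidation of the benzyloxy arenes by Oxone. The fallback uses known chemistry, a palladium-catalysed intramolecular aryl ether formation on an aryl bromide; it sets out from 11 and 10 and comes back to the route at 23. Steps 7–11 would be run with commercial 2-bromo-4-hydroxybenzaldehyde in place of 12 to give the bromo chalcone F1, its pivalate F2, the (αS,βR)-epoxide F3, the Friedel–Crafts adduct with 10 F4 and the bis-benzyl ether F5. Zn(BH4)2 reduction without the methoxide stage would give the anti alcohol F6. Pd(OAc)2 with 2-(di-tert-butylphosphino)-1,1'-binaphthyl and Cs2CO3 in toluene at 70 °C would then form the O1–C8a bond with retention at C2 to give the 7-O-pivaloyl chroman F7, and NaOMe in MeOH would give 23.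

Step 10. What may go wrong: acyl migration in the Lewis-acid-complexed epoxy ketone (Meinwald rearrangement), erosion of the inversion through a free benzylic cation, or alkylation at oxygen or at C5 of 10. The fallback replaces the epoxide opening by a Hayashi–Miyaura conjugate addition and an enolate hydroxylation; it sets out from 10 and 14 and comes back at 16. N-bromosuccinimide should brominate 10 at C6 to give the bromide F8, and Miyaura borylation (B2pin2, Pd(dppf)Cl2, KOAc, dioxane) should give the boronate F9. Addition of F9 to enone 14 with [Rh(C2H4)2Cl]2 and a chiral diene ligand (enantiomer chosen for the C4 configuration of 16) should give the β,β-diaryl ketone F10, and hydroxylation of its potassium enolate (KN(SiMe3)2, then the matching enantiomer of (camphorsulfonyl)oxaziridine) should give 16.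

Step 5. What may go wrong: ionisation at the p-benzyloxy-stabilised Cβ before ring closure, which would erode the trans selectivity and, through C3 epimerisation of the cis isomer, the optical purity; methanol may also open the epoxide.

Further compounds
F1 | step 13 | (E)-1-[3,4-bis(benzyloxy)phenyl]-3-(2-bromo-4-hydroxyphenyl)prop-2-en-1-one | O=C(/C=C/c1ccc(O)cc1Br)c1ccc(OCc2ccccc2)c(OCc2ccccc2)c1
F2 | step 13 | 3-bromo-4-[(E)-3-[3,4-bis(benzyloxy)phenyl]-3-oxoprop-1-en-1-yl]phenyl 2,2-dimethylpropanoate | CC(C)(C)C(=O)Oc1ccc(/C=C/C(=O)c2ccc(OCc3ccccc3)c(OCc3ccccc3)c2)c(Br)c1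
F3 | step 13 | 3-bromo-4-[(2R,3S)-3-[3,4-bis(benzyloxy)benzoyl]oxiran-2-yl]phenyl 2,2-dimethylpropanoate | O=C(c1ccc(OCc2ccccc2)c(OCc2ccccc2)c1)[C@H]1O[C@@H]1c1ccc(OC(=O)C(C)(C)C)cc1Br
F4 | step 13 | 2-bromo analogue of 16 (bromine on the pivaloyloxyphenyl ring, ortho to the propanone chain) | O=C(c1ccc(OCc2ccccc2)c(OCc2ccccc2)c1)[C@@H](O)[C@H](c1ccc(OC(=O)C(C)(C)C)cc1Br)c1cc2c(c(OCc3ccccc3)c1OCc1ccccc1)O[C@H](c1ccc(OCc3ccccc3)c(OCc3ccccc3)c1)[C@@H](O)C2
F5 | step 13 | 2-bromo analogue of 17 | O=C(c1ccc(OCc2ccccc2)c(OCc2ccccc2)c1)[C@@H](OCc1ccccc1)[C@H](c1ccc(OC(=O)C(C)(C)C)cc1Br)c1cc2c(c(OCc3ccccc3)c1OCc1ccccc1)O[C@H](c1ccc(OCc3ccccc3)c(OCc3ccccc3)c1)[C@@H](OCc1ccccc1)C2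
F6 | step 13 | 2-bromo analogue of 18 | O[C@H](c1ccc(OCc2ccccc2)c(OCc2ccccc2)c1)[C@@H](OCc1ccccc1)[C@H](c1ccc(OC(=O)C(C)(C)C)cc1Br)c1cc2c(c(OCc3ccccc3)c1OCc1ccccc1)O[C@H](c1ccc(OCc3ccccc3)c(OCc3ccccc3)c1)[C@@H](OCc1ccccc1)C2
F7 | step 13 | 7-O-pivaloyl derivative of 23 | CC(C)(C)C(=O)Oc1ccc2c(c1)O[C@H](c1ccc(OCc3ccccc3)c(OCc3ccccc3)c1)[C@@H](OCc1ccccc1)[C@H]2c1cc2c(c(OCc3ccccc3)c1OCc1ccccc1)O[C@H](c1ccc(OCc3ccccc3)c(OCc3ccccc3)c1)[C@@H](OCc1ccccc1)C2
F8 | step 10 | (2R,3S)-7,8-bis(benzyloxy)-2-[3,4-bis(benzyloxy)phenyl]-6-bromochroman-3-ol | Brc1cc2c(c(OCc3ccccc3)c1OCc1ccccc1)O[C@H](c1ccc(OCc3ccccc3)c(OCc3ccccc3)c1)[C@@H](O)C2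
F9 | step 10 | (2R,3S)-7,8-bis(benzyloxy)-2-[3,4-bis(benzyloxy)phenyl]-6-(4,4,5,5-tetramethyl-1,3,2-dioxaborolan-2-yl)chroman-3-ol | CC1(C)OB(OC1(C)C)c1cc2c(c(OCc3ccccc3)c1OCc1ccccc1)O[C@H](c1ccc(OCc3ccccc3)c(OCc3ccccc3)c1)[C@@H](O)C2
F10 | step 10 | 2-deoxy analogue of 16 (β,β-diaryl ketone, C3 as in 16) | O=C(c1ccc(OCc2ccccc2)c(OCc2ccccc2)c1)C[C@H](c1ccc(OC(=O)C(C)(C)C)cc1)c1cc2c(c(OCc3ccccc3)c1OCc1ccccc1)O[C@H](c1ccc(OCc3ccccc3)c(OCc3ccccc3)c1)[C@@H](O)C2
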